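The numbers in the tables are simulated from invented constants; noise was put on by code.

The constant to carry here is a half-time. Partner is charged mole for mole with the two substrates together, so if the substrates stay equal, partner and substrate fall as one second-order pair. The fraction left is then 1/(1+t/τ), where τ is the time at which partner used equals partner left. This is the one clock of the ledger, and you read it from the runs.

| flask | left-handed substrate | right-handed substrate | partner | catalyst | added ligand | remark | time |
|---|---|---|---|---|---|---|---|
| alder | 25 mM | 25 mM | 2 equiv | 1.5 mol% | 0.88 mM | run made earlier |  |
| oak | 56 mM | 56 mM | 2 equiv | 1.5 mol% | 0.88 mM | run made earlier |  |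
| flask | 37 mM | 37 mM | 2.00 equiv | 1.5 mol% | 0.88 mM |  | 3.0 min |

| run | time / min | left-handed product / % | right-handed product / % | left-handed substrate / % |
|---|---|---|---|---|
| alder | 0.667 | 7.1 | 2.0 | 44.9 |
| alder | 1.33 | 10.8 | 2.4 | 41.7 |
| alder | 2.00 | 17.2 | 4.3 | 38.5 |
| alder | 2.50 | 19.7 | 5.8 | 38.2 |
| alder | 3.00 | 21.1 | 6.2 | 35.7 |
| alder | 4.00 | 26.6 | 8.7 | 32.2 |
| oak | 0.250 | 20.8 | 5.3 | 35.0 |
| oak | 0.667 | 38.9 | 9.8 | 25.8 |
| oak | 1.33 | 51.0 | 14.8 | 16.7 |
| oak | 2.00 | 55.7 | 17.9 | 12.9 |
| oak | 3.00 | 59.5 | 22.7 | 8.9 |
| oak | 4.00 | 59.8 | 25.1 | 8.3 |

(standard deviation of a reading: 0.5 percentage points)

- catalyst is single-handed; left-handed substrate and right-handed substrate are mirror images of each other, charged as a racemate, each of them at the stated concentration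
- an excess is below zero if the other one leads

- left-handed product and right-handed product together, in percent of the left-handed substrate and right-handed substrate charged together, at 3.0 min
- excess of left-handed product over right-handed product in the product at 3.0 min
- whether the exchange between left-handed substrate and right-handed substrate keeps pace with the reaction: how far the product's excess at 3.0 min gets from its value without exchange to its value with instant exchange (above 80 % keeps pace, below 20 % hardly takes part, else lags behind)

In oak, τ reads 0.703 min at 0.667 min and 0.711 min at 4.00 min, so in oak the clock reads steady between those two readings. In alder the last reading gives 7.33 min. Between the two charges τ falls as the charge to the power 2.89, steeper than the 2 you get if working catalyst simply scales with the charge. My interpolation gives the flask 2.36 min.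

Now the books for the flask at 3.0 min, as I reckon them. Partner used comes to 56.0 % of the charge. The excess read from alder and oak, taken at the flask's conversion, is 49.5 %. So 41.9 % is entered as left-handed product, 14.1 % as right-handed product and 44.0 % as unreacted substrates. Exchange should keep pace (dynamic kinetic resolution): oak at 3.00 min holds 59.5 % left-handed product, more than the 50.0 % charged left-handed, with left-handed substrate at 8.9 % and right-handed substrate at 8.90 %.

The forecast says 57 % and 51 %, a little above my two figures, and it says keeps pace, on the ground that “exchange is much faster than reaction”.

The flask gives 53.4 %, 49.9 % and keeps pace, so its τ reads 2.62 min against the 2.36 min reckoned.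

    partner + catalyst + left-handed substrate → catalyst + left-handed product (k = 1900 M⁻² s⁻¹)
    partner + catalyst + right-handed substrate → catalyst + right-handed product (k = 400 M⁻² s⁻¹)
    left-handed substrate ⇌ right-handed substrate (k = 0.290 s⁻¹)
    left-handed product ⇌ right-handed product (k = 0.00120 s⁻¹)
    catalyst + added ligand ⇌ idle complex, settled at all times (K = 16000 M⁻¹)

At 0.955 min the reaction in the flask uses left-handed substrate at 0.027 of the rate of the forward exchange step alone, which is slower than that step. The excess in the flask gets 98 % of the way to its instant-exchange value. In a neighbour of the flask with 0.800 equiv of partner and its other charges unchanged, partner is r = 0.400 of the substrates together, and substrates over partner grows from 1/r as exp((1−r)t/τ). That gives 24.9 % product, and that neighbour stands at 24.9 %.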